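The plan reads C7–C8–C9–C10 (C7 the methine on rings A and C, C8 and C9 the two CH(CH3) carbons, C10 the ring D methylene) as C2–C3–C4–C5 of a 5-aryl butenolide. A removable benzylic C–O stereocentre at C10 sends a methyl cuprate to the opposite face of C9. The new methyl then sends iodomethane to the opposite face of C8, so two C–CH3 bonds and both stereocentres arise in one flask. The precursor is the (S)-butenolide bearing ring D as its para-silyloxyphenyl group. Hydrogenolysis erases the temporary centre, the carboxyl carbon becomes C7, and C8 steers the closing Friedel–Crafts union with ring A.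

Key step: step 4

Labels: ring A = trihydroxyphenyl ring, ring B = 4-methoxyphenyl ring, ring C = 4-hydroxyphenyl ring on C7, ring D = 4-hydroxyphenyl ring on C10. The target is (7R,8S,9R).

Assumption: (S)-BINOL is taken to direct the alkynylzinc of step 2 to the Si face of the aldehyde, as it does with other organozinc reagents; if the opposite sense were found, (R)-BINOL would be used and nothing else would change.

Step 1
Reactants: 1 4-hydroxybenzaldehyde
Product: 2 4-(triisopropylsilyloxy)benzaldehyde
Conditions: TIPSCl, imidazole, DMF, rt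
Reagents that add atoms: chlorotriisopropylsilane, CC(C)[Si](Cl)(C(C)C)C(C)C
Why: Imidazole-promoted silylation of a phenol (silyl ether protection) is routine, and the bulky TIPS ether is chosen because it must later survive cuprate, hydrogenation, aryllithium and catalytic acid.

Step 2
Reactants: 2 4-(triisopropylsilyloxy)benzaldehyde; 3 methyl propiolate
Product: 5 methyl (R)-4-hydroxy-4-[4-(triisopropylsilyloxy)phenyl]but-2-ynoate, via alkynylzinc 4 (not isolated)
Conditions: 3 (4 equiv), Et2Zn (4 equiv), (S)-BINOL (40 mol %), HMPA (2 equiv), CH2Cl2, rt; Ti(OiPr)4 (1 equiv); then 2, rt; aq NH4Cl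
Reagents that add atoms: diethylzinc, CC[Zn]CC (its ethylzinc unit is kept only in 4)
Why: This is a catalytic asymmetric alkynylation of an aromatic aldehyde by a propiolate-derived alkynylzinc under BINOL–titanium control, in which Si-face delivery sets the carbinol centre as R (alkynyl outranks aryl) and which avoids an aryl alkynyl ketone whose two π substituents a reduction catalyst could hardly tell apart.

Step 3
Reactants: 5 methyl (R)-4-hydroxy-4-[4-(triisopropylsilyloxy)phenyl]but-2-ynoate
Product: 7 (S)-5-[4-(triisopropylsilyloxy)phenyl]furan-2(5H)-one, via Z-hydroxy enoate 6 (not isolated)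
Conditions: H2 (1 atm), Pd/CaCO3 poisoned with Pb(OAc)2, quinoline (cat.), EtOAc, rt; filter; PPTS (cat.), CH2Cl2, rt
Reagents that add atoms: none
Why: Syn semihydrogenation of the alkyne on poisoned palladium gives the Z-enoate, whose hydroxyl sits next to the ester and lactonises under near-neutral conditions, so the base-sensitive centre is untouched and its descriptor changes from R to S only because aryl outranks alkenyl.

Step 4
Reactants: 7 (S)-5-[4-(triisopropylsilyloxy)phenyl]furan-2(5H)-one
Product: 9 (3S,4S,5S)-3,4-dimethyl-5-[4-(triisopropylsilyloxy)phenyl]dihydrofuran-2(3H)-one, via lithium enolate 8 (not isolated)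
Conditions: Me2CuLi (2 equiv, from MeLi and a slight excess of CuBr·SMe2), Et2O, −78 °C, slow addition of 7; then MeI (10 equiv), DMPU–THF, −78 → −20 °C; aq NH4Cl/NH3
Reagents that add atoms: lithium dimethylcuprate, [Li+].C[Cu-]C; iodomethane, CI
Why: Me2CuLi binds the C3=C4 π bond of 7 on the face away from the C5 aryl group, transfers methyl to C4 through a transient trivalent copper σ-complex and leaves lithium enolate 8; MeI, assisted by DMPU, then alkylates C3 of 8 in an SN2 step on the face away from the new C4 methyl. The closest known reaction type is the anti-selective conjugate addition of lithium dialkylcuprates to 5-substituted butenolides coupled with trans alkylation of the resulting lactone enolate (tandem vicinal difunctionalisation). No ring is closed, so no mode of closure applies. C4 (future C9) is controlled by the C5 aryl substituent and C3 (future C8) by the C4 methyl, and because the trans,trans lactone is also the more stable C3 epimer, any cis isomer can be corrected by base equilibration. The step needs chemoselectivity for 1,4-addition over removal of the allylic, benzylic C5–H, together with facial selectivity at C4 and C3. The substrate secures this through its electron-releasing para-silyloxy group, which lowers the C5–H acidity, and through the flat five-membered ring, in which the C5 aryl group blocks one whole face, while the absence of free MeLi and the slow addition of 7 to excess cuprate keep 7 away from strong base and from enolate 8.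

Step 5
Reactants: 9 (3S,4S,5S)-3,4-dimethyl-5-[4-(triisopropylsilyloxy)phenyl]dihydrofuran-2(3H)-one
Product: 10 (2S,3R)-2,3-dimethyl-4-[4-(triisopropylsilyloxy)phenyl]butanoic acid
Conditions: H2 (1–4 atm), 10 % Pd/C, EtOAc–AcOH, rt
Reagents that add atoms: none
Why: Hydrogenolysis of a benzylic C–O bond (the lactone is a secondary benzylic ester activated by the para oxygen donor) turns C5 into the C10 methylene and frees the acid, while C8 and C9 take no part and the aryl silyl ether is inert to H2.

Step 6
Reactants: 10 (2S,3R)-2,3-dimethyl-4-[4-(triisopropylsilyloxy)phenyl]butanoic acid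
Product: 12 (2S,3R)-N-methoxy-N,2,3-trimethyl-4-[4-(triisopropylsilyloxy)phenyl]butanamide, via acyl imidazole 11 (not isolated)
Conditions: 1,1'-carbonyldiimidazole, CH2Cl2, rt; then MeNHOMe·HCl, rt
Reagents that add atoms: N,O-dimethylhydroxylamine hydrochloride, CNOC.Cl; 1,1'-carbonyldiimidazole, O=C(n1ccnc1)n1ccnc1 (its imidazolyl group is kept only in 11)
Why: Amide coupling through the acyl imidazole (Weinreb amide synthesis) needs no added strong base, so the α-stereocentre C8 is not at risk.

Step 7
Reactants: 13 4-bromophenol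
Product: 14 (4-bromophenoxy)triisopropylsilane
Conditions: TIPSCl, imidazole, DMF, rt
Reagents that add atoms: chlorotriisopropylsilane, CC(C)[Si](Cl)(C(C)C)C(C)C
Why: The same phenol silylation as in step 1 masks the acidic hydroxyl of ring C before metalation.

Step 8
Reactants: 12 (2S,3R)-N-methoxy-N,2,3-trimethyl-4-[4-(triisopropylsilyloxy)phenyl]butanamide; 14 (4-bromophenoxy)triisopropylsilane
Product: 17 (2S,3R)-2,3-dimethyl-1,4-bis[4-(triisopropylsilyloxy)phenyl]butan-1-one, via aryllithium 15 (not isolated), via tetrahedral adduct 16 (not isolated)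
Conditions: 14, n-BuLi, THF, −78 °C; then 12, −78 → −20 °C; cold 0.5 M HCl
Reagents that add atoms: n-butyllithium, [Li]CCCC (its lithium is kept only in 15 and 16)
Why: Bromine–lithium exchange followed by the Weinreb ketone synthesis works because chelated adduct 16 holds until the cold acidic quench, which rules out over-addition and keeps the enolisable C8 centre away from base.

Step 9
Reactants: 17 (2S,3R)-2,3-dimethyl-1,4-bis[4-(triisopropylsilyloxy)phenyl]butan-1-one
Product: 18 (2S,3R)-2,3-dimethyl-1,4-bis[4-(triisopropylsilyloxy)phenyl]butan-1-ol (both C1 epimers)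
Conditions: NaBH4, THF–MeOH, 0 °C
Reagents that add atoms: none
Why: Borohydride reduction of an aryl ketone is reliable, and the new carbinol centre needs no control because ionisation in step 11 erases it.

Step 10
Reactants: 19 phloroglucinol; 20 3-(4-methoxyphenyl)propanenitrile
Product: 22 3-(4-methoxyphenyl)-1-(2,4,6-trihydroxyphenyl)propan-1-one, via ketiminium chloride 21 (not isolated)
Conditions: ZnCl2, HCl (g), Et2O, 0 °C; then H2O, reflux
Reagents that add atoms: water, O; hydrogen chloride, Cl (its chloride is kept only in 21)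
Why: The Houben–Hoesch acylation is the classical entry to monoacylphloroglucinols, since the ketiminium salt deactivates ring A against a second acylation and the ring B methyl ether is untouched.

Step 11
Reactants: 18 (2S,3R)-2,3-dimethyl-1,4-bis[4-(triisopropylsilyloxy)phenyl]butan-1-ol (both C1 epimers); 22 3-(4-methoxyphenyl)-1-(2,4,6-trihydroxyphenyl)propan-1-one
Product: 24 1-{3-[(1R,2S,3R)-2,3-dimethyl-1,4-bis[4-(triisopropylsilyloxy)phenyl]butyl]-2,4,6-trihydroxyphenyl}-3-(4-methoxyphenyl)propan-1-one, via benzylic cation 23 (not isolated)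
Conditions: 22 (3 equiv), Bi(OTf)3 (5 mol %), MeNO2–CH2Cl2, −20 → 0 °C
Reagents that add atoms: none
Why: Acid-catalysed SN1-type Friedel–Crafts alkylation of an electron-rich arene by an α-branched, para-oxygenated benzylic alcohol is a known diastereoselective reaction class, and here 1,3-allylic strain in planar cation 23 holds C8–H in the cation plane beside the ring C ortho C–H, the C9 chain covers one face and ring A bonds to C7 from the face of the smaller C8 methyl, which sets 7R next to 8S, while the two free ring A positions are equivalent, excess 22 curbs double alkylation and the silyl ether kept on ring D prevents irreversible ipso capture of C7.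

Step 12
Reactants: 24 1-{3-[(1R,2S,3R)-2,3-dimethyl-1,4-bis[4-(triisopropylsilyloxy)phenyl]butyl]-2,4,6-trihydroxyphenyl}-3-(4-methoxyphenyl)propan-1-one
Product: 25 1-{3-[(1R,2S,3R)-1,4-bis(4-hydroxyphenyl)-2,3-dimethylbutyl]-2,4,6-trihydroxyphenyl}-3-(4-methoxyphenyl)propan-1-one (CNP0193401.2)
Conditions: Bu4NF, AcOH, THF, 0 °C
Reagents that add atoms: none
Why: Fluoride-mediated cleavage of both aryl silyl ethers is fast at low temperature, and the acetic acid buffer keeps the polyphenol protonated so that C7 cannot epimerise by retro-addition through a quinone methide.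

Compound list
1 | 4-hydroxybenzaldehyde | O=Cc1ccc(O)cc1 | starting material
2 | 4-(triisopropylsilyloxy)benzaldehyde | O=Cc1ccc(O[Si](C(C)C)(C(C)C)C(C)C)cc1 | intermediate
3 | methyl propiolate | C#CC(=O)OC | starting material
4 | ethyl(3-methoxy-3-oxoprop-1-ynyl)zinc | CC[Zn]C#CC(=O)OC | intermediate
5 | methyl (R)-4-hydroxy-4-[4-(triisopropylsilyloxy)phenyl]but-2-ynoate | COC(=O)C#C[C@H](O)c1ccc(O[Si](C(C)C)(C(C)C)C(C)C)cc1 | intermediate
6 | methyl (S,Z)-4-hydroxy-4-[4-(triisopropylsilyloxy)phenyl]but-2-enoate | COC(=O)/C=C\[C@H](O)c1ccc(O[Si](C(C)C)(C(C)C)C(C)C)cc1 | intermediate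
7 | (S)-5-[4-(triisopropylsilyloxy)phenyl]furan-2(5H)-one | O=C1C=C[C@@H](c2ccc(O[Si](C(C)C)(C(C)C)C(C)C)cc2)O1 | intermediate
8 | lithium (4S,5S)-4-methyl-5-[4-(triisopropylsilyloxy)phenyl]-4,5-dihydrofuran-2-olate | [Li+].[O-]C1=C[C@H](C)[C@@H](c2ccc(O[Si](C(C)C)(C(C)C)C(C)C)cc2)O1 | intermediate
9 | (3S,4S,5S)-3,4-dimethyl-5-[4-(triisopropylsilyloxy)phenyl]dihydrofuran-2(3H)-one | C[C@@H]1C(=O)O[C@H](c2ccc(O[Si](C(C)C)(C(C)C)C(C)C)cc2)[C@H]1C | intermediate
10 | (2S,3R)-2,3-dimethyl-4-[4-(triisopropylsilyloxy)phenyl]butanoic acid | C[C@H](C(=O)O)[C@H](C)Cc1ccc(O[Si](C(C)C)(C(C)C)C(C)C)cc1 | intermediate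
11 | (2S,3R)-1-(imidazol-1-yl)-2,3-dimethyl-4-[4-(triisopropylsilyloxy)phenyl]butan-1-one | C[C@H](C(=O)n1ccnc1)[C@H](C)Cc1ccc(O[Si](C(C)C)(C(C)C)C(C)C)cc1 | intermediate
12 | (2S,3R)-N-methoxy-N,2,3-trimethyl-4-[4-(triisopropylsilyloxy)phenyl]butanamide | C[C@H](C(=O)N(C)OC)[C@H](C)Cc1ccc(O[Si](C(C)C)(C(C)C)C(C)C)cc1 | intermediate
13 | 4-bromophenol | Oc1ccc(Br)cc1 | starting material
14 | (4-bromophenoxy)triisopropylsilane | CC(C)[Si](Oc1ccc(Br)cc1)(C(C)C)C(C)C | intermediate
15 | [4-(triisopropylsilyloxy)phenyl]lithium | [Li]c1ccc(O[Si](C(C)C)(C(C)C)C(C)C)cc1 | intermediate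
16 | lithium alkoxide adduct of 15 to the amide carbonyl of 12 (C7 bears O–, N(OMe)Me and ring C) | [Li+].[O-]C(c1ccc(O[Si](C(C)C)(C(C)C)C(C)C)cc1)(N(C)OC)[C@@H](C)[C@H](C)Cc1ccc(O[Si](C(C)C)(C(C)C)C(C)C)cc1 | intermediate
17 | (2S,3R)-2,3-dimethyl-1,4-bis[4-(triisopropylsilyloxy)phenyl]butan-1-one | O=C(c1ccc(O[Si](C(C)C)(C(C)C)C(C)C)cc1)[C@@H](C)[C@H](C)Cc1ccc(O[Si](C(C)C)(C(C)C)C(C)C)cc1 | intermediate
18 | (2S,3R)-2,3-dimethyl-1,4-bis[4-(triisopropylsilyloxy)phenyl]butan-1-ol, both C1 epimers | OC(c1ccc(O[Si](C(C)C)(C(C)C)C(C)C)cc1)[C@@H](C)[C@H](C)Cc1ccc(O[Si](C(C)C)(C(C)C)C(C)C)cc1 | intermediate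
19 | phloroglucinol | Oc1cc(O)cc(O)c1 | starting material
20 | 3-(4-methoxyphenyl)propanenitrile | COc1ccc(CCC#N)cc1 | starting material
21 | 3-(4-methoxyphenyl)-1-(2,4,6-trihydroxyphenyl)propan-1-iminium chloride | [Cl-].COc1ccc(CCC(=[NH2+])c2c(O)cc(O)cc2O)cc1 | intermediate
22 | 3-(4-methoxyphenyl)-1-(2,4,6-trihydroxyphenyl)propan-1-one | COc1ccc(CCC(=O)c2c(O)cc(O)cc2O)cc1 | intermediate
23 | (2R,3R)-2,3-dimethyl-1,4-bis[4-(triisopropylsilyloxy)phenyl]butan-1-ylium | [CH+](c1ccc(O[Si](C(C)C)(C(C)C)C(C)C)cc1)[C@@H](C)[C@H](C)Cc1ccc(O[Si](C(C)C)(C(C)C)C(C)C)cc1 | intermediate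
24 | 1-{3-[(1R,2S,3R)-2,3-dimethyl-1,4-bis[4-(triisopropylsilyloxy)phenyl]butyl]-2,4,6-trihydroxyphenyl}-3-(4-methoxyphenyl)propan-1-one | COc1ccc(CCC(=O)c2c(O)cc(O)c([C@@H](c3ccc(O[Si](C(C)C)(C(C)C)C(C)C)cc3)[C@@H](C)[C@H](C)Cc3ccc(O[Si](C(C)C)(C(C)C)C(C)C)cc3)c2O)cc1 | intermediate
25 | 1-{3-[(1R,2S,3R)-1,4-bis(4-hydroxyphenyl)-2,3-dimethylbutyl]-2,4,6-trihydroxyphenyl}-3-(4-methoxyphenyl)propan-1-one | COc1ccc(CCC(=O)c2c(O)cc(O)c([C@@H](c3ccc(O)cc3)[C@@H](C)[C@H](C)Cc3ccc(O)cc3)c2O)cc1 | target

Total step count: 12. Longest linear sequence: 10 (steps 1–6, 8, 9, 11, 12).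

Steps most likely to fail

Risk 1, step 4.
- **What may go wrong:** proton transfer from C5–H of 7 to the cuprate or to enolate 8, which costs material and enantiopurity. The copper-containing enolate may also methylate sluggishly, and proton exchange between 8 and 9 may lead to double methylation.
- **Fallback, from 7 back to 9:** the two C–CH3 bonds are made in separate operations. Me2CuLi is combined with Me3SiCl in THF at −78 °C, which speeds up the 1,4-addition and caps the oxygen at once as the neutral trimethylsilyl ketene acetal F1. Dilute acid on work-up gives (4S,5S)-4-methyl-5-[4-(triisopropylsilyloxy)phenyl]dihydrofuran-2(3H)-one F2, which is purified. LiN(SiMe3)2 at −78 °C then regenerates copper-free enolate 8, and MeI gives 9 by the same trans alkylation.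

Risk 2, step 11.
- **What may go wrong:** insufficient facial discrimination at planar C7. Proton loss from C8 could give a styrene whose reprotonation would scramble C8, and ring D could capture the cation.
- **Fallback, from 18 back to 25:** the cation is replaced by a neutral electrophile under catalyst control. Bu4NF/AcOH removes both silyl groups to give (2S,3R)-1,4-bis(4-hydroxyphenyl)-2,3-dimethylbutan-1-ol F3. A chiral phosphoric acid, (R)-3,3'-bis(2,4,6-triisopropylphenyl)-1,1'-binaphthyl-2,2'-diyl hydrogen phosphate or its antipode (whichever reinforces the substrate bias), dehydrates F3 to the para-quinone methide 4-[(2S,3R)-4-(4-hydroxyphenyl)-2,3-dimethylbutylidene]cyclohexa-2,5-dien-1-one F4. The acid holds F4 and the most acidic hydroxyl of excess 22 in one hydrogen-bonded assembly. 1,6-Addition and rearomatisation should then give 25 directly.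

Risk 3, step 2.
- **What may go wrong:** slow addition to the electron-rich aldehyde, or insufficient enantioselectivity.
- **Fallback, from 2 and 3 back to 5:** the centre is set by reagent-controlled reduction instead of C–C bond formation. LiN(iPr)2 at −78 °C converts 3 into lithium 3-methoxy-3-oxoprop-1-ynide F5, which adds to 2 to give racemic methyl 4-hydroxy-4-[4-(triisopropylsilyloxy)phenyl]but-2-ynoate F6. MnO2 oxidises it to methyl 4-oxo-4-[4-(triisopropylsilyloxy)phenyl]but-2-ynoate F7. Midland reduction with B-isopinocampheyl-9-borabicyclo[3.3.1]nonane made from (+)-α-pinene treats the linear alkynyl group as the small substituent and should give the (R)-carbinol 5.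

Further compounds
F1 | step 4 | trimethylsilyl ketene acetal, {[(2S,3S)-3-methyl-2-[4-(triisopropylsilyloxy)phenyl]-2,3-dihydrofuran-5-yl]oxy}trimethylsilane | C[Si](C)(C)OC1=C[C@H](C)[C@@H](c2ccc(O[Si](C(C)C)(C(C)C)C(C)C)cc2)O1
F2 | step 4 | (4S,5S)-4-methyl-5-[4-(triisopropylsilyloxy)phenyl]dihydrofuran-2(3H)-one | O=C1C[C@H](C)[C@@H](c2ccc(O[Si](C(C)C)(C(C)C)C(C)C)cc2)O1
F3 | step 11 | (2S,3R)-1,4-bis(4-hydroxyphenyl)-2,3-dimethylbutan-1-ol, both C1 epimers | OC(c1ccc(O)cc1)[C@@H](C)[C@H](C)Cc1ccc(O)cc1
F4 | step 11 | 4-[(2S,3R)-4-(4-hydroxyphenyl)-2,3-dimethylbutylidene]cyclohexa-2,5-dien-1-one | O=C1C=CC(=C[C@@H](C)[C@H](C)Cc2ccc(O)cc2)C=C1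
F5 | step 2 | lithium 3-methoxy-3-oxoprop-1-ynide | [Li]C#CC(=O)OC
F6 | step 2 | racemic methyl 4-hydroxy-4-[4-(triisopropylsilyloxy)phenyl]but-2-ynoate | COC(=O)C#CC(O)c1ccc(O[Si](C(C)C)(C(C)C)C(C)C)cc1
F7 | step 2 | methyl 4-oxo-4-[4-(triisopropylsilyloxy)phenyl]but-2-ynoate | COC(=O)C#CC(=O)c1ccc(O[Si](C(C)C)(C(C)C)C(C)C)cc1
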